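**Assumptions (one line each).** The enantiomer of the bromochlorination ligand in step 13 is chosen by a test reaction to give the (5S,6S) series. Compounds 1 and 12, (+)-Ipc2BOMe and the ligand are purchased. The route has not been run; the stereochemical outcomes below are predictions from standard models.

## Retrosynthetic overview

1. The cyclohexane is closed last: 19 ⇐ diimide reduction of cyclohexene 18 ⇐ ring-closing metathesis of 1,7-diene 17.
2. The C–Br/C–Cl pair is set on the open chain (17 ⇐ 15 ⇐ 14) by enantioselective anti-bromochlorination of a Z-allylic alcohol. Bromochlorination of a preformed cyclohexene would give the trans-diaxial (wrong) diastereomer.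
3. 14 ⇐ Negishi sp3–sp2 union of the bromo-oxane alkyl iodide 11 with (Z)-vinyl iodide 13 (one step from propargyl alcohol).
4. 11 ⇐ 6-endo bromoetherification of hydroxy acetate 8 ⇐ OH-directed epoxidation and anti vinyl-cuprate opening ⇐ asymmetric allylation of the lactol of 3-methylbutenolide.
5. Ring order: oxane first (step 8), cyclohexane second (step 16).

## Route

**Step 1**
Reactants: 1, 3-methylfuran-2(5H)-one
Product: 2, 3-methyl-2,5-dihydrofuran-2-ol (lactol, anomeric mixture)
Conditions: DIBAL-H (1.05 equiv), CH2Cl2, −78 °C; Rochelle-salt work-up, no acid; used crude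
Reagents that add atoms: none
Why: Partial lactone-to-lactol hydride reduction; the ring locks the masked 4-hydroxy-enal in the Z geometry needed later, and no lasting stereocentre is formed.

**Step 2**
Reactants: 2
Product: 3, (2Z,4R)-3-methylocta-2,7-diene-1,4-diol
Conditions: (+)-Ipc2B(allyl) [from (+)-Ipc2BOMe and allylMgBr, 2.2 equiv], Et2O, −78 → 0 °C; then NaOH, H2O2
Reagents that add atoms: B-allyldiisopinocampheylborane, C=CCB(C1CC2CC(C1C)C2(C)C)C1CC2CC(C1C)C2(C)C (allyl group)
Why: Brown asymmetric allylboration of the open hydroxy-enal form through a chair transition state; the (+)-Ipc reagent (the one that gives (R)-carbinols when the aldehyde substituent outranks allyl, as with PhCHO) sets C-4 as R.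

**Step 3**
Reactants: 3
Product: 4, (2Z,4R)-1-[(tert-butyldimethylsilyl)oxy]-3-methylocta-2,7-dien-4-ol
Conditions: TBSCl (1.05 equiv), imidazole, CH2Cl2, −20 °C
Reagents that add atoms: TBSCl, CC(C)(C)[Si](C)(C)Cl
Why: Selective silylation of the primary over the secondary allylic alcohol; leaves only the C-4 OH to direct the next step.

**Step 4**
Reactants: 4
Product: 5, (1R)-1-[(2S,3R)-3-{[(tert-butyldimethylsilyl)oxy]methyl}-2-methyloxiran-2-yl]but-3-en-1-ol
Conditions: mCPBA (1.05 equiv), NaHCO3, CH2Cl2, 0 °C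
Reagents that add atoms: mCPBA, OOC(=O)c1cccc(Cl)c1 (one O)
Why: Henbest hydroxyl-directed epoxidation; A(1,3) strain with the cis CH2OTBS group puts C4–H in the alkene plane, so the hydrogen-bonded peracid delivers oxygen syn to the OH (threo), and the trisubstituted olefin reacts far faster than the terminal one.

**Step 5**
Reactants: 5
Product: 6, (1R)-1-[(2S,3R)-3-{[(tert-butyldimethylsilyl)oxy]methyl}-2-methyloxiran-2-yl]-4-methylpent-3-en-1-ol
Conditions: 2-methyl-2-butene (excess), Grubbs II (3 mol%), CH2Cl2, 40 °C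
Reagents that add atoms: 2-methyl-2-butene, CC=C(C)C (isopropylidene unit)
Why: Olefin cross-metathesis turns the terminal allyl into the prenyl group; done before the second vinyl group exists, so no competing ring closure.

**Step 6**
Reactants: 6
Product: 7, (3S,4R,5R)-3-{[(tert-butyldimethylsilyl)oxy]methyl}-4,8-dimethylnona-1,7-diene-4,5-diol
Conditions: vinylMgBr (4 equiv), CuI (0.3 equiv), THF, −30 → 0 °C
Reagents that add atoms: vinylmagnesium bromide, C=C[Mg]Br
Why: Cuprate SN2 opening of the trisubstituted epoxide at its less substituted carbon with inversion; this sets the vinyl-bearing CH and leaves the tertiary carbinol with the epoxide configuration.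

**Step 7**
Reactants: 7
Product: 8, (3S,4R,5R)-3-{[(tert-butyldimethylsilyl)oxy]methyl}-4-hydroxy-4,8-dimethylnona-1,7-dien-5-yl acetate
Conditions: Ac2O, pyridine, DMAP (cat.), CH2Cl2, 0 °C
Reagents that add atoms: acetic anhydride, CC(=O)OC(C)=O
Why: Selective acylation of the secondary over the tertiary alcohol; installs the final acetate and blocks that oxygen from competing in the cyclisation.

**Step 8**
Reactants: 8
Product: 9, (2R,3R,5R)-5-bromo-2-[(2S)-1-{[tert-butyl(dimethyl)silyl]oxy}but-3-en-2-yl]-2,6,6-trimethyloxan-3-yl acetate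
Conditions: TBCO (1.1 equiv), MeNO2, 0 °C → rt
Reagents that add atoms: 2,4,4,6-tetrabromocyclohexa-2,5-dienone, BrC1=CC(Br)(Br)C=C(Br)C1=O (one Br)
Why: 6-endo bromoetherification; the tertiary OH opens the prenyl bromonium at the tertiary carbon through a chair transition state with the large butenyl group and Br equatorial, giving 5R.

**Step 9**
Reactants: 9
Product: 10, (2R,3R,5R)-5-bromo-2-[(2S)-1-hydroxybut-3-en-2-yl]-2,6,6-trimethyloxan-3-yl acetate
Conditions: HF·pyridine, THF/pyridine, 0 °C → rt
Reagents that add atoms: none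
Why: Fluoride-mediated desilylation under buffered acidic conditions that spare the acetate and the secondary bromide.

**Step 10**
Reactants: 10
Product: 11, (2R,3R,5R)-5-bromo-2-[(2R)-1-iodobut-3-en-2-yl]-2,6,6-trimethyloxan-3-yl acetate
Conditions: I2, PPh3, imidazole, CH2Cl2, 0 °C
Reagents that add atoms: iodine, II
Why: Appel-type iodination of the primary alcohol; the descriptor changes only because of CIP priorities, not geometry.

**Step 11**
Reactants: 12, prop-2-yn-1-ol
Product: 13, (2Z)-3-iodo-2-methylprop-2-en-1-ol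
Conditions: MeMgBr (2.5 equiv), CuI (10 mol%), THF, −10 °C → rt; then I2, −78 → 0 °C
Reagents that add atoms: methylmagnesium bromide, C[Mg]Br; iodine, II
Why: Alkoxide-directed anti-carbomagnesiation of the propargylic alcohol followed by iodinolysis gives the Z-vinyl iodide (I cis to CH2OH).

**Step 12**
Reactants: 11 and 13
Product: 14, (2R,3R,5R)-5-bromo-2-[(3R,5Z)-7-hydroxy-6-methylhepta-1,5-dien-3-yl]-2,6,6-trimethyloxan-3-yl acetate
Conditions: 11, Zn dust (activated), LiCl, THF, 25 °C; then 13, Pd(OAc)2 (2 mol%), SPhos (4 mol%), THF, 25 °C (zinc reagent added slowly)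
Reagents that add atoms: none
Why: Negishi sp3–sp2 cross-coupling; zinc inserts into the primary C–I bond only, and the vinyl iodide couples with retention, so the Z-allylic alcohol is delivered directly.

**Step 13**
Reactants: 14
Product: 15, (2R,3R,5R)-5-bromo-2-[(3R,5S,6S)-5-bromo-6-chloro-7-hydroxy-6-methylhept-1-en-3-yl]-2,6,6-trimethyloxan-3-yl acetate
Conditions: NBS (1.1 equiv), ClTi(OiPr)3 (1.1 equiv), Burns chiral Schiff-base ligand (20–30 mol%), hexanes/CH2Cl2, −20 °C
Reagents that add atoms: N-bromosuccinimide, BrN1C(=O)CCC1=O; chlorotitanium triisopropoxide, CC(C)O[Ti](Cl)(OC(C)C)OC(C)C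
Why: Burns Ti-catalysed enantioselective bromochlorination of an allylic alcohol; the ligand selects the bromonium face and Ti-bound chloride opens it anti at the tertiary carbon, so anti addition to the Z-olefin gives the (5S,6S) pair that becomes trans Br/Cl in the ring.

**Step 14**
Reactants: 15
Product: 16, (2R,3R,5R)-5-bromo-2-[(3R,5S,6S)-5-bromo-6-chloro-6-methyl-7-oxohept-1-en-3-yl]-2,6,6-trimethyloxan-3-yl acetate
Conditions: Dess–Martin periodinane, NaHCO3, CH2Cl2, 0 °C → rt
Reagents that add atoms: none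
Why: Dess–Martin oxidation to an aldehyde that has no α-hydrogen, so it cannot epimerise or eliminate.

**Step 15**
Reactants: 16
Product: 17, (2R,3R,5R)-5-bromo-2-[(3R,5S,6S)-5-bromo-6-chloro-6-methylocta-1,7-dien-3-yl]-2,6,6-trimethyloxan-3-yl acetate
Conditions: Ph3P=CH2 (from Ph3PCH3Br/KHMDS, 1.2 equiv), THF, −78 → 0 °C
Reagents that add atoms: methylenetriphenylphosphorane, C=P(c1ccccc1)(c1ccccc1)c1ccccc1 (CH2)
Why: Wittig methylenation gives the second terminal vinyl group; low temperature and near-stoichiometric ylide protect the acetate and the halides.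

**Step 16**
Reactants: 17
Product: 18, (2R,3R,5R)-5-bromo-2-[(1R,4S,5S)-5-bromo-4-chloro-4-methylcyclohex-2-en-1-yl]-2,6,6-trimethyloxan-3-yl acetate
Conditions: Hoveyda–Grubbs II (5 mol%), CH2Cl2 (0.005 M), 40 °C
Reagents that add atoms: none
Why: Ring-closing metathesis of the two terminal vinyl groups closes the six-membered carbocycle with loss of ethylene; no stereocentre is touched.

**Step 17**
Reactants: 18
Product: 19, 8-acetylcaespitol
Conditions: 2-nitrobenzenesulfonylhydrazide, Et3N, CH2Cl2, rt (diimide generated in situ)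
Reagents that add atoms: none
Why: Diimide syn-hydrogenation of the cis-disubstituted ring alkene; it leaves the C–Br and C–Cl bonds and the acetate intact, giving the (1S,3S,4S) ring.

## Compound list

1 | 3-methylfuran-2(5H)-one | CC1=CCOC1=O | starting material
2 | 3-methyl-2,5-dihydrofuran-2-ol | CC1=CCOC1O | intermediate
3 | (2Z,4R)-3-methylocta-2,7-diene-1,4-diol | OC/C=C(C)\[C@H](O)CC=C | intermediate
4 | (2Z,4R)-1-[(tert-butyldimethylsilyl)oxy]-3-methylocta-2,7-dien-4-ol | CC(C)(C)[Si](C)(C)OC/C=C(C)\[C@H](O)CC=C | intermediate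
5 | (1R)-1-[(2S,3R)-3-(TBSO-methyl)-2-methyloxiran-2-yl]but-3-en-1-ol | CC(C)(C)[Si](C)(C)OC[C@H]1O[C@@]1(C)[C@H](O)CC=C | intermediate
6 | (1R)-1-[(2S,3R)-3-(TBSO-methyl)-2-methyloxiran-2-yl]-4-methylpent-3-en-1-ol | CC(C)(C)[Si](C)(C)OC[C@H]1O[C@@]1(C)[C@H](O)CC=C(C)C | intermediate
7 | (3S,4R,5R)-3-(TBSO-methyl)-4,8-dimethylnona-1,7-diene-4,5-diol | CC(C)(C)[Si](C)(C)OC[C@H](C=C)[C@@](C)(O)[C@H](O)CC=C(C)C | intermediate
8 | (3S,4R,5R)-3-(TBSO-methyl)-4-hydroxy-4,8-dimethylnona-1,7-dien-5-yl acetate | CC(C)(C)[Si](C)(C)OC[C@H](C=C)[C@@](C)(O)[C@H](OC(C)=O)CC=C(C)C | intermediate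
9 | (2R,3R,5R)-5-bromo-2-[(2S)-1-(TBSO)but-3-en-2-yl]-2,6,6-trimethyloxan-3-yl acetate | CC(=O)O[C@@H]1C[C@@H](Br)C(C)(C)O[C@]1(C)[C@H](CO[Si](C)(C)C(C)(C)C)C=C | intermediate
10 | (2R,3R,5R)-5-bromo-2-[(2S)-1-hydroxybut-3-en-2-yl]-2,6,6-trimethyloxan-3-yl acetate | CC(=O)O[C@@H]1C[C@@H](Br)C(C)(C)O[C@]1(C)[C@H](CO)C=C | intermediate
11 | (2R,3R,5R)-5-bromo-2-[(2R)-1-iodobut-3-en-2-yl]-2,6,6-trimethyloxan-3-yl acetate | CC(=O)O[C@@H]1C[C@@H](Br)C(C)(C)O[C@]1(C)[C@H](CI)C=C | intermediate
12 | prop-2-yn-1-ol | C#CCO | starting material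
13 | (2Z)-3-iodo-2-methylprop-2-en-1-ol | OC/C(C)=C\I | intermediate
14 | (2R,3R,5R)-5-bromo-2-[(3R,5Z)-7-hydroxy-6-methylhepta-1,5-dien-3-yl]-2,6,6-trimethyloxan-3-yl acetate | CC(=O)O[C@@H]1C[C@@H](Br)C(C)(C)O[C@]1(C)[C@H](C/C=C(C)\CO)C=C | intermediate
15 | (2R,3R,5R)-5-bromo-2-[(3R,5S,6S)-5-bromo-6-chloro-7-hydroxy-6-methylhept-1-en-3-yl]-2,6,6-trimethyloxan-3-yl acetate | CC(=O)O[C@@H]1C[C@@H](Br)C(C)(C)O[C@]1(C)[C@H](C[C@H](Br)[C@@](C)(Cl)CO)C=C | intermediate
16 | (2R,3R,5R)-5-bromo-2-[(3R,5S,6S)-5-bromo-6-chloro-6-methyl-7-oxohept-1-en-3-yl]-2,6,6-trimethyloxan-3-yl acetate | CC(=O)O[C@@H]1C[C@@H](Br)C(C)(C)O[C@]1(C)[C@H](C[C@H](Br)[C@@](C)(Cl)C=O)C=C | intermediate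
17 | (2R,3R,5R)-5-bromo-2-[(3R,5S,6S)-5-bromo-6-chloro-6-methylocta-1,7-dien-3-yl]-2,6,6-trimethyloxan-3-yl acetate | CC(=O)O[C@@H]1C[C@@H](Br)C(C)(C)O[C@]1(C)[C@H](C[C@H](Br)[C@@](C)(Cl)C=C)C=C | intermediate
18 | (2R,3R,5R)-5-bromo-2-[(1R,4S,5S)-5-bromo-4-chloro-4-methylcyclohex-2-en-1-yl]-2,6,6-trimethyloxan-3-yl acetate | CC(=O)O[C@@H]1C[C@@H](Br)C(C)(C)O[C@]1(C)[C@H]1C=C[C@](C)(Cl)[C@@H](Br)C1 | intermediate
19 | 8-acetylcaespitol, (2R,3R,5R)-5-bromo-2-[(1S,3S,4S)-3-bromo-4-chloro-4-methylcyclohexyl]-2,6,6-trimethyloxan-3-yl acetate | CC(=O)O[C@@H]1C[C@@H](Br)C(C)(C)O[C@]1(C)[C@H]1CC[C@](C)(Cl)[C@@H](Br)C1 | target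

## Step count

Total steps: 17.
Longest linear sequence: 16 (steps 1–10, then 12–17). The second fragment, vinyl iodide 13, takes one step (step 11).

## Three steps most likely to fail, with fallbacks

1. **Step 8, bromoetherification.** Risks are competing 5-exo closure to a tetrahydrofuran, the C-5 epimer and a modest yield. Fallback: build the C–Br and C–O bonds in separate stereospecific operations. Shi epoxidation of the prenyl olefin of 8, then bromide opening at the secondary carbon (inversion) to the bromohydrin, then acid-promoted cyclisation of the tertiary carbinol through the bromonium ion.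

2. **Step 13, bromochlorination.** Risks are incomplete facial control on this substituted Z-allylic alcohol and mismatching with the existing stereocentres. Fallback: give up catalyst control. Run a plain anti-bromochlorination (NBS with a chloride salt), where the Z geometry still fixes the Br/Cl relative configuration, and separate the two anti diastereomers at the stage of 15 or 18.

3. **Step 2, allylboration of the lactol.** Risks are dehydration of 2 to 3-methylfuran and consumption of the borane by the lactol OH. Fallback: set C-4 by ketone reduction instead. Make (Z)-3-iodobut-2-en-1-ol TBS ether from 2-butyn-1-ol (Red-Al, then I2; TBSCl), add its alkenyllithium to N-methoxy-N-methylbut-3-enamide, and reduce the resulting enone with a CBS catalyst to reach 4 directly.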